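The disconnection cuts the two bonds that join the cyclobutane to its pyranone rings, C3–C6′ and C4–C6″ (C6′, C6″: the pyranone carbons bonded to the cyclobutane). C3 and C4 are vicinal quaternary ring carbons, and the meso photoadduct of maleic and dimethylmaleic anhydride carries a carboxyl on exactly these two carbons. In one photoredox operation the key step replaces both carboxyls by silylalkynes and rebuilds both quaternary stereocentres anti to the C1/C2 esters; no ring closes. Its precursor is the enantiopure 3,4-diacid with a C1 methyl and a C2 tert-butyl ester, obtained by alkaloid-mediated methanolysis of the unhindered anhydride. Each alkyne then supplies C6′ and C5′ of a pyranone, closed by gold catalysis and O-methylated.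

Key step: step 5

Locants used throughout: C1 carries CO2Me, C2 the other CH-bound carboxyl, C3 and C4 the methyl groups; pyranone atoms are primed. The "lower face" is the face of the C1/C2 carboxyls and both methyls, the "upper face" the opposite one. Descriptors refer to these locants.

Assumption: quinidine is taken to open dianhydride 3 at the carbonyl on the future C1, the sense it shows with simple cis-fused meso anhydrides; the configuration of 4 is checked at that stage and quinine would be used instead if the sense proved opposite.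

Step 1
Reactants: 1 maleic anhydride; 2 2,3-dimethylmaleic anhydride
Product: 3 meso cis-anti-cis 3,4-dimethylcyclobutane-1,2,3,4-tetracarboxylic 1,2:3,4-dianhydride (anhydride rings on opposite faces)
Conditions: hν (350 nm), benzophenone (10 mol%), 1 (4 equiv), EtOAc, rt; crystallisation
Reagents that add atoms: none
Why: Triplet-sensitised crossed [2+2] photocycloaddition (the reaction type of the maleic anhydride photodimerisation): the five-membered rings fix both cis fusions and the 1,4-biradical should close to the less crowded anti dianhydride, which sets the relative configuration of all four ring carbons, while excess 1 diverts excited 2 from self-dimerisation and the much less soluble homodimer of 1 is removed by crystallisation.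

Step 2
Reactants: 3 meso dianhydride
Product: 4 (1R,2S,3R,4S)-1-methyl 2-hydrogen 3,4-dimethylcyclobutane-1,2,3,4-tetracarboxylate 3,4-anhydride (CO2Me and CO2H cis on the lower face)
Conditions: quinidine (1.1 equiv), MeOH (3 equiv), toluene, −55 °C; cold 1 M HCl wash
Reagents that add atoms: methanol, CO
Why: Cinchona-alkaloid-mediated desymmetrising methanolysis of a meso anhydride: the quinuclidine nitrogen delivers methanol as a general base to one of the two enantiotopic carbonyls of the unhindered anhydride (the one on the future C1), which fixes the absolute configuration of all four stereocentres, while the anhydride flanked by two quaternary carbons is too hindered to react at this temperature.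

Step 3
Reactants: 4 half-ester anhydride
Product: 5 (1R,2S,3R,4S)-1-methyl 2-tert-butyl 3,4-dimethylcyclobutane-1,2,3,4-tetracarboxylate 3,4-anhydride
Conditions: Cl3CC(=NH)OtBu (2.5 equiv), CH2Cl2/cyclohexane, rt
Reagents that add atoms: tert-butyl 2,2,2-trichloroacetimidate, CC(C)(C)OC(=N)C(Cl)(Cl)Cl
Why: Acid-promoted O-alkylation of the carboxylic acid by the trichloroacetimidate (tert-butyl cation transfer) needs no base, so the anhydride, the methyl ester and the epimerisable C1/C2 centres stay untouched.

Step 4
Reactants: 5 diester anhydride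
Product: 6 (1R,2S,3R,4S)-1-methyl 2-tert-butyl 3,4-dihydrogen 3,4-dimethylcyclobutane-1,2,3,4-tetracarboxylate (the 3,4-diacid; both CO2H on the upper face)
Conditions: LiOH (2.1 equiv), THF/H2O, 0 °C; then 1 M HCl to pH 3 at 0 °C, EtOAc; dried without heat and used at once
Reagents that add atoms: lithium hydroxide, [Li+].[OH-]
Why: Hydroxide opening of the strained tetrasubstituted anhydride (anhydride saponification) should be far faster than attack on the methyl or tert-butyl ester at 0 °C; the cis-diacid is liberated cold and used directly because on standing or warming it can lose water back to 5, which would only return starting material.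

Step 5
Reactants: 6 the 3,4-diacid; 7 1-[(triisopropylsilyl)ethynyl]-1,2-benziodoxol-3(1H)-one
Product: 9 1-methyl 2-tert-butyl (1R,2S,3R,4S)-3,4-dimethyl-3,4-bis[(triisopropylsilyl)ethynyl]cyclobutane-1,2-dicarboxylate, via monoalkynyl monoacid 8 (not isolated)
Conditions: 7 (3.0 equiv), 4CzIPN (5 mol%), Cs2CO3 (2.5 equiv), degassed CH2Cl2/DMF 4:1 (0.1 M), blue LEDs (455 nm), rt
Reagents that add atoms: none
Why: Photoexcited 4CzIPN oxidises a caesium carboxylate of 6, CO2 is lost, and the tertiary cyclobutyl radical adds to the iodine-bound alkyne carbon of 7 and expels the iodanyl radical, which the reduced photocatalyst turns into 2-iodobenzoate, so the cycle repeats at the second carboxylate via 8 (shown as the C3-alkynyl isomer; its C4 counterpart reacts on in the same way). The closest known reaction type is the photoredox decarboxylative alkynylation of single tertiary carboxylic acids with ethynylbenziodoxolones; running it twice on a vicinal diacid is an untested extension of that chemistry. No ring is closed; only the C3–C(sp) and C4–C(sp) bonds are made. Both quaternary stereocentres are rebuilt from planar radicals under substrate control: the alkyne should enter on the upper face, which carries only H at the neighbouring CH carbon and the slim carboxylate or alkyne at the other neighbour, because the lower face is flanked by an ester and a methyl group. The step needs radical trapping to beat oxidation of the radical followed by loss of the second CO2 to a cyclobutene; excess 7 at high concentration, the absence of any stoichiometric oxidant and ester protection of the C1/C2 carboxyls are meant to secure this.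

Step 6
Reactants: 9 bis(silylalkyne)
Product: 10 1-methyl 2-tert-butyl (1R,2S,3S,4R)-3,4-diethynyl-3,4-dimethylcyclobutane-1,2-dicarboxylate (same geometry; the C3/C4 descriptors change only formally)
Conditions: TBAF (2.4 equiv), AcOH (2.4 equiv), THF, 0 °C to rt
Reagents that add atoms: none
Why: Fluoride-induced protodesilylation of the two C(sp)–Si bonds; the acetic acid buffer supplies the proton and keeps the medium from epimerising the cis C1/C2 diester.

Step 7
Reactants: 11 2,2,5-trimethyl-1,3-dioxane-4,6-dione (methyl Meldrum's acid)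
Product: 12 3-tert-butoxy-2-methyl-3-oxopropanoic acid (racemic)
Conditions: t-BuOH, reflux
Reagents that add atoms: tert-butanol, CC(C)(C)O
Why: Thermal alcoholysis of the Meldrum's acid ring: tert-butanol opens the cyclic acylal and acetone is lost, giving the malonic half-ester in one step.

Step 8
Reactants: 10 bis(terminal alkyne); 12 malonic half-ester
Product: 14 1-methyl 2-tert-butyl (1R,2S,3S,4R)-3,4-bis(5-tert-butoxy-4-methyl-3,5-dioxopent-1-yn-1-yl)-3,4-dimethylcyclobutane-1,2-dicarboxylate (mixture of epimers at the two side-chain CHMe carbons), via acid chloride 13 (not isolated)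
Conditions: 12 (3.2 equiv), 1-chloro-N,N,2-trimethylprop-1-en-1-amine (3.2 equiv), CH2Cl2, 0 °C; then added slowly to 10, PdCl2(PPh3)2 (5 mol%), CuI (10 mol%), Et3N (2.5 equiv), THF, 0 °C to rt
Reagents that add atoms: none
Why: Acyl Sonogashira coupling: the acid chloride, made under neutral conditions with the chloroenamine, adds oxidatively to zerovalent palladium (formed in the flask from the divalent precatalyst), the copper acetylide of each alkyne transmetallates and reductive elimination gives the ynone; the new side-chain CHMe centres are uncontrolled and are erased when the pyranones form.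

Step 9
Reactants: 14 bis(alkynyl β-keto ester)
Product: 15 1-methyl 2-tert-butyl (1R,2S,3R,4S)-3,4-bis(4-hydroxy-3-methyl-2-oxo-2H-pyran-6-yl)-3,4-dimethylcyclobutane-1,2-dicarboxylate
Conditions: Ph3PAuNTf2 (10 mol%), MeNO2/AcOH 4:1, rt
Reagents that add atoms: none
Why: Gold-catalysed 6-endo-dig lactonisation of tert-butyl 3-oxoalk-4-ynoates: monovalent gold activates each ynone, the tert-butyl ester carbonyl oxygen attacks the electrophilic β-carbon (future C6′), isobutene is lost and tautomerisation gives the 4-hydroxy-2-pyranone, so no enol-ether geometry has to be controlled; the C1/C2 esters sit on the ring face opposite the alkynes and cannot compete.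

Step 10
Reactants: 15 bis(4-hydroxypyranone)
Product: 16 1-methyl 2-tert-butyl (1R,2S,3R,4S)-3,4-bis(4-methoxy-3-methyl-2-oxo-2H-pyran-6-yl)-3,4-dimethylcyclobutane-1,2-dicarboxylate
Conditions: Me2SO4 (3 equiv), K2CO3 (4 equiv), acetone, 40 °C
Reagents that add atoms: dimethyl sulfate, COS(=O)(=O)OC
Why: O-Alkylation of the vinylogous acid: with dimethyl sulfate and K2CO3 in acetone, 4-hydroxy-2-pyranones are methylated at the 4-oxygen to give the 4-methoxy-2-pyranone, not the 2-methoxy-4-pyranone, and the mild base leaves both esters and the C1/C2 centres alone.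

Step 11
Reactants: 16 tert-butyl ester
Product: 17 (1R,2S,3R,4S)-1-methyl 2-hydrogen 3,4-bis(4-methoxy-3-methyl-2-oxo-2H-pyran-6-yl)-3,4-dimethylcyclobutane-1,2-dicarboxylate (CNP0481603.1)
Conditions: TFA/CH2Cl2 1:3, 0 °C to rt
Reagents that add atoms: none
Why: Acidolysis of the tert-butyl ester (loss of isobutene through the tert-butyl cation) frees the C2 acid without touching the methyl ester, the pyranone enol ethers or any stereocentre.

Compound list
1 | maleic anhydride | O=C1OC(=O)C=C1 | starting material
2 | 2,3-dimethylmaleic anhydride | CC1=C(C)C(=O)OC1=O | starting material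
3 | meso cis,anti,cis-3,4-dimethylcyclobutane-1,2,3,4-tetracarboxylic 1,2:3,4-dianhydride | O1C(=O)[C@@H]2[C@H](C1=O)[C@@](C)(C(=O)O3)[C@@]2(C)C3=O | intermediate
4 | (1R,2S,3R,4S)-1-methyl 2-hydrogen 3,4-dimethylcyclobutane-1,2,3,4-tetracarboxylate 3,4-anhydride | COC(=O)[C@@H]1[C@H](C(=O)O)[C@@](C)(C(=O)O2)[C@@]1(C)C2=O | intermediate
5 | (1R,2S,3R,4S)-1-methyl 2-tert-butyl 3,4-dimethylcyclobutane-1,2,3,4-tetracarboxylate 3,4-anhydride | COC(=O)[C@@H]1[C@H](C(=O)OC(C)(C)C)[C@@](C)(C(=O)O2)[C@@]1(C)C2=O | intermediate
6 | (1R,2S,3R,4S)-1-methyl 2-tert-butyl 3,4-dihydrogen 3,4-dimethylcyclobutane-1,2,3,4-tetracarboxylate (3,4-diacid) | COC(=O)[C@@H]1[C@H](C(=O)OC(C)(C)C)[C@@](C)(C(=O)O)[C@@]1(C)C(=O)O | intermediate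
7 | 1-[(triisopropylsilyl)ethynyl]-1,2-benziodoxol-3(1H)-one | CC(C)[Si](C(C)C)(C(C)C)C#CI1OC(=O)c2ccccc12 | starting material
8 | 1-methyl 2-tert-butyl 4-hydrogen (1R,2S,3R,4S)-3,4-dimethyl-3-[(triisopropylsilyl)ethynyl]cyclobutane-1,2,4-tricarboxylate (monoalkynyl monoacid; present as its caesium salt) | COC(=O)[C@@H]1[C@H](C(=O)OC(C)(C)C)[C@@](C)(C#C[Si](C(C)C)(C(C)C)C(C)C)[C@@]1(C)C(=O)O | intermediate (not isolated)
9 | 1-methyl 2-tert-butyl (1R,2S,3R,4S)-3,4-dimethyl-3,4-bis[(triisopropylsilyl)ethynyl]cyclobutane-1,2-dicarboxylate | COC(=O)[C@@H]1[C@H](C(=O)OC(C)(C)C)[C@@](C)(C#C[Si](C(C)C)(C(C)C)C(C)C)[C@@]1(C)C#C[Si](C(C)C)(C(C)C)C(C)C | intermediate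
10 | 1-methyl 2-tert-butyl (1R,2S,3S,4R)-3,4-diethynyl-3,4-dimethylcyclobutane-1,2-dicarboxylate | COC(=O)[C@@H]1[C@H](C(=O)OC(C)(C)C)[C@@](C)(C#C)[C@@]1(C)C#C | intermediate
11 | 2,2,5-trimethyl-1,3-dioxane-4,6-dione | CC1C(=O)OC(C)(C)OC1=O | starting material
12 | 3-tert-butoxy-2-methyl-3-oxopropanoic acid (racemic) | CC(C(=O)O)C(=O)OC(C)(C)C | intermediate
13 | tert-butyl 3-chloro-2-methyl-3-oxopropanoate (racemic) | CC(C(=O)Cl)C(=O)OC(C)(C)C | intermediate (not isolated)
14 | 1-methyl 2-tert-butyl (1R,2S,3S,4R)-3,4-bis(5-tert-butoxy-4-methyl-3,5-dioxopent-1-yn-1-yl)-3,4-dimethylcyclobutane-1,2-dicarboxylate (side-chain CHMe epimers) | COC(=O)[C@@H]1[C@H](C(=O)OC(C)(C)C)[C@@](C)(C#CC(=O)C(C)C(=O)OC(C)(C)C)[C@@]1(C)C#CC(=O)C(C)C(=O)OC(C)(C)C | intermediate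
15 | 1-methyl 2-tert-butyl (1R,2S,3R,4S)-3,4-bis(4-hydroxy-3-methyl-2-oxo-2H-pyran-6-yl)-3,4-dimethylcyclobutane-1,2-dicarboxylate | COC(=O)[C@@H]1[C@H](C(=O)OC(C)(C)C)[C@@](C)(c2cc(O)c(C)c(=O)o2)[C@@]1(C)c1cc(O)c(C)c(=O)o1 | intermediate
16 | 1-methyl 2-tert-butyl (1R,2S,3R,4S)-3,4-bis(4-methoxy-3-methyl-2-oxo-2H-pyran-6-yl)-3,4-dimethylcyclobutane-1,2-dicarboxylate | COC(=O)[C@@H]1[C@H](C(=O)OC(C)(C)C)[C@@](C)(c2cc(OC)c(C)c(=O)o2)[C@@]1(C)c1cc(OC)c(C)c(=O)o1 | intermediate
17 | (1R,2S,3R,4S)-1-methyl 2-hydrogen 3,4-bis(4-methoxy-3-methyl-2-oxo-2H-pyran-6-yl)-3,4-dimethylcyclobutane-1,2-dicarboxylate (CNP0481603.1) | COC(=O)[C@@H]1[C@H](C(=O)O)[C@@](C)(c2cc(OC)c(C)c(=O)o2)[C@@]1(C)c1cc(OC)c(C)c(=O)o1 | target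

Total step count: 11. Longest linear sequence: 10 (steps 1–6 and 8–11; step 7 is a one-step side branch).

Steps most likely to fail

1. Step 5 (twofold decarboxylative alkynylation). The sequence may stall after the first coupling. The intermediate radical may be oxidised and lose the second CO2, forming a ring alkene. The alkyne may also be delivered to the lower face. Fallback, from 5 to 9, with the two carboxyls unveiled one at a time so that each coupling is the established single-acid reaction and no free neighbouring carboxylate is present in the first one: anhydride 5 is opened with allyl alcohol (DMAP, Et3N, CH2Cl2, 40 °C) to the mono-allyl ester mono-acid F1 (attack at the less shielded C4 carbonyl expected; the regioisomer converges). A single photoredox alkynylation with 7 (4CzIPN, Cs2CO3, blue LEDs) then gives the mono-alkyne allyl ester F2. Pd(PPh3)4 and morpholine remove the allyl group to give monoalkynyl monoacid 8, here isolated, and a second single alkynylation with 7 rejoins the route at 9.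

2. Step 8 (twofold acyl Sonogashira). The amine may dehydrochlorinate the α-acidic acid chloride to a ketene before it reaches palladium, and the second alkyne may couple incompletely. Fallback, from 10 to 14, with no amine present during acylation: 10 is heated with Bu3SnOMe (toluene, 60 °C, methanol removed) to the bis(tributylstannyl)alkyne F3. Stille acylation of F3 with acid chloride 13 (PdCl2(PPh3)2, 1,2-dichloroethane, 50 °C, neutral) then rejoins the route at 14.

3. Step 9 (twofold gold lactonisation). Attack of the ester oxygen at the alkyne carbon next to a quaternary centre may be slow, may divert to the 5-exo mode, or may stop after one ring. Fallback, from 10 to 15, which builds the pyranone from a ketone, not from an activated alkyne: Markovnikov hydration of both alkynes (Ph3PAuNTf2, MeOH/H2O, 60 °C) gives the bis(methyl ketone) F4. TMSOTf and Et3N (CH2Cl2, 0 °C) convert it to the bis(trimethylsilyl enol ether) F5. Methylmalonyl dichloride (Et2O, −78 °C to rt) then closes each 4-hydroxy-3-methyl-2-pyranone by C-acylation followed by O-acylation and rejoins the route at 15.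

Further compounds
F1 | step 5 | 1-methyl 2-tert-butyl 4-allyl 3-hydrogen (1R,2S,3R,4S)-3,4-dimethylcyclobutane-1,2,3,4-tetracarboxylate | COC(=O)[C@@H]1[C@H](C(=O)OC(C)(C)C)[C@@](C)(C(=O)O)[C@@]1(C)C(=O)OCC=C
F2 | step 5 | 1-methyl 2-tert-butyl 4-allyl (1R,2S,3R,4S)-3,4-dimethyl-3-[(triisopropylsilyl)ethynyl]cyclobutane-1,2,4-tricarboxylate | COC(=O)[C@@H]1[C@H](C(=O)OC(C)(C)C)[C@@](C)(C#C[Si](C(C)C)(C(C)C)C(C)C)[C@@]1(C)C(=O)OCC=C
F3 | step 8 | 1-methyl 2-tert-butyl (1R,2S,3R,4S)-3,4-dimethyl-3,4-bis[(tributylstannyl)ethynyl]cyclobutane-1,2-dicarboxylate | COC(=O)[C@@H]1[C@H](C(=O)OC(C)(C)C)[C@@](C)(C#C[Sn](CCCC)(CCCC)CCCC)[C@@]1(C)C#C[Sn](CCCC)(CCCC)CCCC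
F4 | step 9 | 1-methyl 2-tert-butyl (1R,2S,3R,4S)-3,4-diacetyl-3,4-dimethylcyclobutane-1,2-dicarboxylate | COC(=O)[C@@H]1[C@H](C(=O)OC(C)(C)C)[C@@](C)(C(C)=O)[C@@]1(C)C(C)=O
F5 | step 9 | 1-methyl 2-tert-butyl (1R,2S,3R,4S)-3,4-dimethyl-3,4-bis[1-(trimethylsilyloxy)ethenyl]cyclobutane-1,2-dicarboxylate | COC(=O)[C@@H]1[C@H](C(=O)OC(C)(C)C)[C@@](C)(C(=C)O[Si](C)(C)C)[C@@]1(C)C(=C)O[Si](C)(C)C
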